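- Z is the limiting reagent, since the charge of G is twice that of Z, and each J that forms brings one E with it, so I take [E] = [J].

| flask | Z | G | temperature | remark | time |
|---|---|---|---|---|---|
| summer | 32 mM | 64 mM | 100 °C | the very flask that is asked about, followed so far |  |
| spring | 32 mM | 64 mM | 106 °C | run made earlier |  |
| flask | 32 mM | 64.0 mM | 100 °C |  | 10 h |

- summer (time / h: J / %): 0.833: 6.6; 2.50: 21.8; 5.00: 32.3; 8.00: 35.0; 10.0: 39.0
- spring (time / h: J / %): 0.833: 11.2; 2.50: 27.1; 5.00: 34.3; 8.00: 35.5; 10.0: 33.7

(each reading ± 1 percentage point)

- in percentages every species weighs as the Z in it: one X counts as two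
- as a solid, counted per litre of solution: G
- additions bring no volume worth counting
- what was read earlier has a scatter of 1 percentage point, one standard deviation
- steps that have been proposed: Z + D <-> L; 2 Z -> X; L <-> J + E; G <-> D
- at the start none of G is in solution

- gamma: at 10 h add Z, 50.0 % of the amount charged, then wait 20 h
- zeta: change nothing and wait 20 h more
- eta: at 10 h take out 90 % of the E then present, then wait 20 h
- beta: at 10 h raise the temperature by 20 K, then wait 20 h

- J, in percent of the Z first charged, at 10 h
- which option adds most J ("none" when 2 percentage points or less is all one gets) (gamma / zeta / eta / beta / none)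
- J present, in percent of the Z first charged, after zeta
- J present, in percent of the Z first charged, after beta

- Extreme one has no way back: J levels off as [Z] falls, and X holds what J does not. But a loss of second order in [Z] trails off slowly, whereas the spring run reads 34.3 % at 5.00 h and 33.7 % at 10.0 h, flat within the scatter. I therefore lean to extreme two.
- Extreme two loses nothing to X: the forward rate, proportional to [Z][D], meets the backward rate, proportional to [J][E]. Dividing one by the other removes time, and if solid G holds [D] steady, as I assume, the balance quotient (an apparent equilibrium constant) [J][E]/[Z] stays constant.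
- The summer readings at 8.00 h and 10.0 h average 37.0 %, which is 11.8 mM of J. Counting the remaining Z as free gives the balance quotient 6.95 mM.
- The real flask lies between the extremes: any Z held as L or X lowers [Z], so this value is a floor.
- I put this quotient back for gamma and eta, which stay at 100 °C, the temperature it was read at; it cannot serve beta, which changes the temperature. Adding Z gives 10 percentage points. Taking out E gives 16 points, which is more, so I choose eta.
- The forecast gives 36.8 % now, 37 % after zeta and 34.5 % after beta, and it picks gamma: “Adding Z is the robust choice”. There I differ from it.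
- The simulation gives 36.9 % now, 35.8 % after zeta and 24.9 % after beta. The best option is eta, which adds 15 points, against 8 points for gamma and −12 points for beta.

    Z + D ⇌ L (K = 13.0 M⁻¹, k = 0.0148 M⁻¹ s⁻¹, Ea = 61.0 kJ mol⁻¹, ΔH = −4.00 kJ mol⁻¹)
    2 Z → X (k = 4.84 × 10⁻⁵ M⁻¹ s⁻¹, Ea = 103 kJ mol⁻¹)
    L ⇌ J + E (K = 0.110 M, k = 0.00110 s⁻¹, Ea = 101 kJ mol⁻¹, ΔH = −26.0 kJ mol⁻¹)
    G ⇌ D, rate k4*(cs4 - [D]) while solid is left; crystals form when [D] > cs4 (solubility = 5.70 mM, k = 0.00215 s⁻¹)
    (constants at 100 °C)

- In the summer flask at 10.0 h, the simulated state gives [J][E]/[Z] = 8.07 mM, above my floor, with L at 3.99 % and X at 4.93 %. For the neighbour flask with 8.0 mM of Z, the quotient 6.95 mM with [E] = [J] gives 59.4 % J. That neighbour flask stores 39.3 % Z and 57.0 % J.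

The numbers in the tables are calculated for substances that don't exist, noise included.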